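**Plan**
- Retrosynthesis: the 5-OH and 7-OH are masked as benzyl ethers and the 3-OMe is traced back through 3-OH to 3-H, giving flavone 14. Ring C of 14 is then cut at C4–C3 and at O1–C2.
- Enabling feature: the carbonyl carbon C4 sits on C4a, next to the O1-bearing C8a. Ring A plus C4 is therefore a salicylaldehyde (7): its formyl C–H becomes the C4–C3 bond and its ortho hydroxyl becomes O1. C3, C2 and ring B arrive as an aroyl carbene equivalent, the sulfoxonium ylide 12.
- Forward, ring A: phloroglucinol is tri-O-benzylated, dibrominated, doubly methoxylated, formylated, and one ortho benzyl ether is cleaved to give 7. Ring B is bought as 2,4,5-trimethoxybenzoic acid and converted into 12 in two steps.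
- Ring C is the only ring made and closes in step 8 (7 + 12 → 14). C3 is then hydroxylated and O-methylated, and the benzyl ethers are removed.
- Stereochemistry: the target has no stereogenic unit, so nothing has to be set. The transient epoxide 15 is racemic and both its centres vanish on rearrangement.

Key step: step 8

Assumption: because the target is achiral, "single enantiomer" is read as the one constitution drawn.

Step 1
Reactants: 1 phloroglucinol
Product: 2 1,3,5-tris(benzyloxy)benzene
Conditions: BnBr (3.3 equiv), K2CO3, DMF, rt → 60 °C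
Reagents that add atoms: benzyl bromide, BrCc1ccccc1
Why: Williamson O-alkylation of the three phenoxides with a weak base in a dipolar aprotic solvent should favour the tris-ether over C-benzylated by-products, which are removed by crystallisation.

Step 2
Reactants: 2 1,3,5-tris(benzyloxy)benzene
Product: 3 1,3,5-tris(benzyloxy)-2,4-dibromobenzene
Conditions: NBS (2.05 equiv), CH2Cl2–MeCN, 0 °C → rt, dark
Reagents that add atoms: N-bromosuccinimide, O=C1CCC(=O)N1Br
Why: Electrophilic aromatic bromination, in which every free position of 2 is ortho/para to three alkoxy groups and the third position is slowed by two inductively withdrawing bromines, so two equivalents should stop at the dibromide.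

Step 3
Reactants: 3 1,3,5-tris(benzyloxy)-2,4-dibromobenzene
Product: 4 1,3,5-tris(benzyloxy)-2,4-dimethoxybenzene
Conditions: NaOMe/MeOH (excess), CuBr (40 mol%), DMF, 110 °C
Reagents that add atoms: sodium methoxide, C[O-].[Na+]
Why: Copper(I)-mediated Ullmann-type methoxylation is the standard way to exchange aryl bromides flanked by two alkoxy groups in polymethoxyarene work, and aryl benzyl ethers are inert to methoxide under these conditions.

Step 4
Reactants: 4 1,3,5-tris(benzyloxy)-2,4-dimethoxybenzene
Product: 6 2,4,6-tris(benzyloxy)-3,5-dimethoxybenzaldehyde, via aryl iminium chloride 5 (not isolated)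
Conditions: POCl3, DMF, 0 → 70 °C; then H2O, 50 °C
Reagents that add atoms: N,N-dimethylformamide, CN(C)C=O; water, O
Why: Vilsmeier–Haack formylation at the only remaining ring hydrogen, which is activated by two ortho and one para benzyloxy group; the non-Lewis-acidic conditions leave the benzyl ethers intact and iminium salt 5 is hydrolysed on work-up.

Step 5
Reactants: 6 2,4,6-tris(benzyloxy)-3,5-dimethoxybenzaldehyde
Product: 7 4,6-bis(benzyloxy)-2-hydroxy-3,5-dimethoxybenzaldehyde
Conditions: MgBr2·OEt2 (2 equiv), PhMe–Et2O, 70 °C; then 1 M HCl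
Reagents that add atoms: none
Why: Carbonyl-chelation-directed ether cleavage, in which magnesium held by the formyl oxygen activates only an ortho benzyloxy oxygen for bromide attack at the benzylic carbon; the two ortho ethers are equivalent by symmetry and the magnesium phenoxide chelate formed first should protect the second, while the para benzyl ether and both methyl ethers stay.

Step 6
Reactants: 8 2,4,5-trimethoxybenzoic acid
Product: 9 2,4,5-trimethoxybenzoyl chloride
Conditions: (COCl)2, DMF (cat.), CH2Cl2, 0 °C → rt; evaporate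
Reagents that add atoms: oxalyl chloride, ClC(=O)C(Cl)=O
Why: Standard DMF-catalysed conversion of an aryl carboxylic acid into its chloride; the crude chloride is used directly after evaporation.

Step 7
Reactants: 9 2,4,5-trimethoxybenzoyl chloride; 10 trimethylsulfoxonium iodide
Product: 12 2-(dimethyl(oxo)-λ6-sulfanylidene)-1-(2,4,5-trimethoxyphenyl)ethan-1-one, via dimethylsulfoxonium methylide 11 (not isolated)
Conditions: 10 (3 equiv), KOtBu (3 equiv), THF, reflux; then 9, 0 °C → rt
Reagents that add atoms: none
Why: Corey–Chaykovsky-type C-acylation of the methylide, a second equivalent of which deprotonates the acylsulfoxonium salt to give the stabilised β-keto sulfoxonium ylide.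

Step 8
Reactants: 7 4,6-bis(benzyloxy)-2-hydroxy-3,5-dimethoxybenzaldehyde; 12 2-(dimethyl(oxo)-λ6-sulfanylidene)-1-(2,4,5-trimethoxyphenyl)ethan-1-one
Product: 14 5,7-bis(benzyloxy)-6,8-dimethoxy-2-(2,4,5-trimethoxyphenyl)-4H-chromen-4-one, via 1,3-diketone 13 (not isolated)
Conditions: [Cp*RhCl2]2 (4 mol%), AgSbF6 (16 mol%), NaOAc (30 mol%), PivOH (1 equiv), DCE, 90 °C, Ar
Reagents that add atoms: none
Why: Chloride abstraction by AgSbF6 gives a cationic Cp*Rh(III) carboxylate that binds the phenoxide of 7 and cleaves the neighbouring formyl C–H by concerted metalation–deprotonation to a five-membered O,C-acyl rhodacycle; 12 then binds through its ylide carbon, loses dimethyl sulfoxide to a rhodium carbene, the acyl group migrates onto the carbene carbon (new C4–C3 bond), and protonolysis by PivOH releases diketone 13 and the catalyst. The closest known reaction type is the Rh(III)-catalysed annulation of salicylaldehydes with aroyl sulfoxonium ylides to 2-arylchromones, applied here to a fully substituted aldehyde. Ring C closes by 6-exo-trig addition of the C8a hydroxyl to the aroyl carbonyl of 13 (new O1–C2 bond), followed by acid-promoted loss of water to the aromatic 4-pyranone. No stereocentre is formed. The step needs chemoselectivity for formyl C–H insertion over O–H insertion of the carbene, over decarbonylation of the acyl rhodium and over aryl C–H activation: the phenoxide chelate fixes the acyl group on rhodium cis to the carbene site, ring A of 7 carries no aryl hydrogen, and the phenoxide is a far better directing group than the ylide carbonyl that could activate C6′–H of 12. Regiochemistry is not in question, because only the hydroxyl ortho to the new diketone can reach the distal carbonyl through a six-membered transition state.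

Step 9
Reactants: 14 5,7-bis(benzyloxy)-6,8-dimethoxy-2-(2,4,5-trimethoxyphenyl)-4H-chromen-4-one
Product: 16 5,7-bis(benzyloxy)-3-hydroxy-6,8-dimethoxy-2-(2,4,5-trimethoxyphenyl)-4H-chromen-4-one, via flavone 2,3-epoxide 15 (not isolated)
Conditions: DMDO (acetone soln, 3 equiv), CH2Cl2, 0 °C → rt; evaporate; then TsOH·H2O (cat.), CH2Cl2, rt
Reagents that add atoms: dimethyldioxirane, CC1(C)OO1
Why: Dioxirane epoxidation of the C2–C3 double bond followed by acid-catalysed opening at C2 (oxocarbenium stabilised by O1 and the aryl group) and loss of H3 should give the 3-hydroxyflavone, both stereocentres of the racemic epoxide being destroyed in the rearrangement.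

Step 10
Reactants: 16 5,7-bis(benzyloxy)-3-hydroxy-6,8-dimethoxy-2-(2,4,5-trimethoxyphenyl)-4H-chromen-4-one
Product: 17 5,7-bis(benzyloxy)-3,6,8-trimethoxy-2-(2,4,5-trimethoxyphenyl)-4H-chromen-4-one
Conditions: MeI, K2CO3, acetone, reflux
Reagents that add atoms: iodomethane, CI
Why: Williamson methylation of the only free hydroxyl, the acidic 3-enol OH, under mild base.

Step 11
Reactants: 17 5,7-bis(benzyloxy)-3,6,8-trimethoxy-2-(2,4,5-trimethoxyphenyl)-4H-chromen-4-one
Product: 18 5,7-dihydroxy-3,6,8-trimethoxy-2-(2,4,5-trimethoxyphenyl)-4H-chromen-4-one (5,7-dihydroxy-3,6,8,2',4',5'-hexamethoxyflavone)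
Conditions: H2 (1 atm), 10% Pd/C, EtOAc–MeOH, rt
Reagents that add atoms: none
Why: Catalytic hydrogenolysis of the two aryl benzyl ethers over palladium; the fully substituted C2–C3 bond of a 3-methoxyflavone and the methyl ethers should not be reduced at one atmosphere and room temperature.

**Compound list**
1 | phloroglucinol (benzene-1,3,5-triol) | Oc1cc(O)cc(O)c1 | starting material
2 | 1,3,5-tris(benzyloxy)benzene | c1ccc(COc2cc(OCc3ccccc3)cc(OCc3ccccc3)c2)cc1 | intermediate
3 | 1,3,5-tris(benzyloxy)-2,4-dibromobenzene | Brc1c(OCc2ccccc2)cc(OCc2ccccc2)c(Br)c1OCc1ccccc1 | intermediate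
4 | 1,3,5-tris(benzyloxy)-2,4-dimethoxybenzene | COc1c(OCc2ccccc2)cc(OCc2ccccc2)c(OC)c1OCc1ccccc1 | intermediate
5 | N-[2,4,6-tris(benzyloxy)-3,5-dimethoxybenzylidene]-N-methylmethanaminium chloride (aryl iminium chloride) | C[N+](C)=Cc1c(OCc2ccccc2)c(OC)c(OCc2ccccc2)c(OC)c1OCc1ccccc1.[Cl-] | intermediate (not isolated)
6 | 2,4,6-tris(benzyloxy)-3,5-dimethoxybenzaldehyde | O=Cc1c(OCc2ccccc2)c(OC)c(OCc2ccccc2)c(OC)c1OCc1ccccc1 | intermediate
7 | 4,6-bis(benzyloxy)-2-hydroxy-3,5-dimethoxybenzaldehyde | COc1c(O)c(C=O)c(OCc2ccccc2)c(OC)c1OCc1ccccc1 | intermediate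
8 | 2,4,5-trimethoxybenzoic acid | COc1cc(OC)c(C(=O)O)cc1OC | starting material
9 | 2,4,5-trimethoxybenzoyl chloride | COc1cc(OC)c(C(=O)Cl)cc1OC | intermediate
10 | trimethylsulfoxonium iodide | C[S+](C)(C)=O.[I-] | starting material
11 | dimethylsulfoxonium methylide | C[S+](C)(=O)[CH2-] | intermediate (not isolated)
12 | 2-(dimethyl(oxo)-λ6-sulfanylidene)-1-(2,4,5-trimethoxyphenyl)ethan-1-one | COc1cc(OC)c(C(=O)C=S(C)(C)=O)cc1OC | intermediate
13 | 1-[4,6-bis(benzyloxy)-2-hydroxy-3,5-dimethoxyphenyl]-3-(2,4,5-trimethoxyphenyl)propane-1,3-dione | COc1cc(OC)c(C(=O)CC(=O)c2c(O)c(OC)c(OCc3ccccc3)c(OC)c2OCc2ccccc2)cc1OC | intermediate (not isolated)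
14 | 5,7-bis(benzyloxy)-6,8-dimethoxy-2-(2,4,5-trimethoxyphenyl)-4H-chromen-4-one | COc1cc(OC)c(-c2cc(=O)c3c(OCc4ccccc4)c(OC)c(OCc4ccccc4)c(OC)c3o2)cc1OC | intermediate
15 | 2,3-epoxide of 14 (oxirane across C2–C3, racemic, ring fusion necessarily cis) | COc1cc(OC)c(C23OC2C(=O)c2c(OCc4ccccc4)c(OC)c(OCc4ccccc4)c(OC)c2O3)cc1OC | intermediate (not isolated)
16 | 5,7-bis(benzyloxy)-3-hydroxy-6,8-dimethoxy-2-(2,4,5-trimethoxyphenyl)-4H-chromen-4-one | COc1cc(OC)c(-c2oc3c(OC)c(OCc4ccccc4)c(OC)c(OCc4ccccc4)c3c(=O)c2O)cc1OC | intermediate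
17 | 5,7-bis(benzyloxy)-3,6,8-trimethoxy-2-(2,4,5-trimethoxyphenyl)-4H-chromen-4-one | COc1cc(OC)c(-c2oc3c(OC)c(OCc4ccccc4)c(OC)c(OCc4ccccc4)c3c(=O)c2OC)cc1OC | intermediate
18 | 5,7-dihydroxy-3,6,8,2',4',5'-hexamethoxyflavone (achiral) | COc1cc(OC)c(-c2oc3c(OC)c(O)c(OC)c(O)c3c(=O)c2OC)cc1OC | target

**Step count**
Total: 11 steps. Longest linear sequence: 9 steps (steps 1–5 and 8–11); steps 6–7 form the convergent ylide branch.

**Steps most likely to fail**

Step 8. Formyl C–H metalation may be slow at an aldehyde twisted out of plane by two ortho oxygen substituents, and the ylide may then be consumed by carbene dimerisation or by functionalisation of its own C6′–H. The fallback builds ring C by enolate chemistry and sets out from 7. Addition of MeMgBr (excess, THF, 0 °C) should give racemic 1-[4,6-bis(benzyloxy)-2-hydroxy-3,5-dimethoxyphenyl]ethan-1-ol F1. Activated MnO2 in CH2Cl2 should oxidise it to 1-[4,6-bis(benzyloxy)-2-hydroxy-3,5-dimethoxyphenyl]ethan-1-one F2. The dilithium enolate of F2 (LiHMDS, 3 equiv, THF, −78 °C) is C-aroylated with acid chloride 9 in a Baker–Venkataraman-type step to give diketone 13, which is isolated here. Catalytic TsOH in toluene then cyclodehydrates 13, and the route is rejoined at 14.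

Step 3. Hydrodebromination may compete with substitution, or the reaction may stop after the first exchange at the doubly flanked C–Br bonds. The fallback replaces direct C–O substitution by C–B formation and oxidation and sets out from 3. Miyaura diborylation (B2pin2, Pd(OAc)2/SPhos, KOAc, dioxane, 90 °C) should give 2,2'-[2,4,6-tris(benzyloxy)-1,3-phenylene]bis(4,4,5,5-tetramethyl-1,3,2-dioxaborolane) F3. Oxidation with H2O2/aq NaOH in THF at 0 °C should give 2,4,6-tris(benzyloxy)benzene-1,3-diol F4. Immediate methylation (MeI, K2CO3, DMF) returns to the route at 4.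

Step 9. Epoxidation of the electron-poor C2–C3 bond may be slow enough that excess dioxirane attacks the electron-rich trimethoxyphenyl ring or the benzylic C–H bonds of the benzyl ethers. The fallback uses directed C3 metalation instead of oxidation of the alkene and sets out from 14. LDA in THF at −78 °C should give 5,7-bis(benzyloxy)-3-lithio-6,8-dimethoxy-2-(2,4,5-trimethoxyphenyl)-4H-chromen-4-one F5. Trapping with B(OMe)3 gives the dimethyl flavon-3-ylboronate, dimethyl [5,7-bis(benzyloxy)-6,8-dimethoxy-4-oxo-2-(2,4,5-trimethoxyphenyl)-4H-chromen-3-yl]boronate F6. Oxidation with H2O2/AcOH returns to the route at flavonol 16.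

**Further compounds**
F1 | step 8 | 1-[4,6-bis(benzyloxy)-2-hydroxy-3,5-dimethoxyphenyl]ethan-1-ol (racemic) | CC(O)c1c(O)c(OC)c(OCc2ccccc2)c(OC)c1OCc1ccccc1
F2 | step 8 | 1-[4,6-bis(benzyloxy)-2-hydroxy-3,5-dimethoxyphenyl]ethan-1-one | CC(=O)c1c(O)c(OC)c(OCc2ccccc2)c(OC)c1OCc1ccccc1
F3 | step 3 | 2,2'-[2,4,6-tris(benzyloxy)-1,3-phenylene]bis(4,4,5,5-tetramethyl-1,3,2-dioxaborolane) | CC1(C)OB(OC1(C)C)c1c(OCc2ccccc2)cc(OCc2ccccc2)c(B2OC(C)(C)C(C)(C)O2)c1OCc1ccccc1
F4 | step 3 | 2,4,6-tris(benzyloxy)benzene-1,3-diol | Oc1c(OCc2ccccc2)cc(OCc2ccccc2)c(O)c1OCc1ccccc1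
F5 | step 9 | 5,7-bis(benzyloxy)-3-lithio-6,8-dimethoxy-2-(2,4,5-trimethoxyphenyl)-4H-chromen-4-one | [Li]c1c(-c2cc(OC)c(OC)cc2OC)oc2c(OC)c(OCc3ccccc3)c(OC)c(OCc3ccccc3)c2c1=O
F6 | step 9 | dimethyl [5,7-bis(benzyloxy)-6,8-dimethoxy-4-oxo-2-(2,4,5-trimethoxyphenyl)-4H-chromen-3-yl]boronate | COB(OC)c1c(-c2cc(OC)c(OC)cc2OC)oc2c(OC)c(OCc3ccccc3)c(OC)c(OCc3ccccc3)c2c1=O
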